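## Analysis of the target

Rubioncolin C (14) is built from two naphthalene-derived halves joined through a single ether oxygen. In the first half, ring A is fully substituted: C1 carries a free hydroxyl, C2 a methyl ester, C3 a prenyl (3-methylbut-2-en-1-yl) group and C4 the ether oxygen; the fused ring B is unsubstituted. The ether oxygen is bound to C2' of a 1,4-naphthoquinone (quinone ring C, benzo ring D), whose C3' carries hydrogen. The molecule has no stereocentre and the prenyl alkene has no E/Z isomerism, so the problem is one of regiochemistry and functional-group compatibility. The sensitive groups are the aryloxyquinone (a vinylogous ester that nucleophiles cleave by addition–elimination, and an oxidant), the electron-rich mono-etherified hydroquinone of ring A, and the prenyl group ortho to an oxygen (acid closes it to a chroman, oxidants to a chromene). Three things make the synthesis hard: four different substituents must sit in a fixed order around ring A; the two para oxygens must be told apart (C1–OH free and chelated to the ester, C4–O arylated); and an oxidisable naphthol must be joined to an oxidising quinone. The strategy rests on C2 of ring A. If C2 and its ester are taken out, C1 and C3 become directly bonded, and what remains is the five-membered ring of a 2-prenylindane-1,3-dione with both oxygens and the prenyl group already in the right order. At the indene oxidation level the two oxygens are also chemically different (one enol, one carbinol), and this difference maps onto C1–O and C4–O of the target.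

## Retrosynthetic reasoning

The last bond cut is the O–Si bond at C1: 14 comes from its C1 silyl ether 13. Keeping C1–O blocked until the end means no free hydroquinone is ever exposed to a quinone; the forward step is a buffered fluoride desilylation that must spare the aryloxyquinone.

The C4–O–C2' ether bond is cut next, giving naphthol 11 and 2-bromo-1,4-naphthoquinone 12. This is the only bond between the two halves, and 12 brings rings C and D complete and at the right oxidation level. The forward reaction is an addition–elimination of the C4 phenoxide on the bromoquinone. It needs only O-selectivity, which is assured because the ortho and para carbons of the phenoxide are substituted.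

Naphthol 11 is traced to the bis-silyl ether 10, which carries a small triethylsilyl group on C4–O and a bulky triisopropylsilyl group on C1–O. Two different silyl groups are used in place of two identical ones so that the C4 oxygen can be freed alone by acid-catalysed solvolysis. Both size and electronics favour this: C1–O is conjugated with the ortho ester and therefore less basic.

The key disconnection removes C2 of ring A with its ester, cutting C1–C2 and C2–C3. This gives the 1H-indene 6 and methyl bromodiazoacetate 8. It is made here because the resulting five-membered ring precursor is symmetric in its carbon skeleton and trivially available, and because the enol oxygen of 6 (triisopropylsilyl) necessarily ends up next to the ester while the carbinol oxygen (triethylsilyl) ends up next to the prenyl group. In the forward direction the rhodium carbenoid from 8 must cyclopropanate the enol ether C=C to give 9. The cyclopropane then opens with loss of bromide and a proton to give the aromatic ring A of 10.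

Indene 6 is simplified by O–Si and C–H disconnections to alcohol 5, the vinylogous silyl ester 4 and the dione 3. O-silylating the dione before reduction removes its acidic proton, so a hydride can reduce the remaining carbonyl cleanly. This order also installs the two silyl groups one at a time on two different oxygens.

Dione 3 is cut at the C2–prenyl bond to indane-1,3-dione 1 and prenyl bromide 2; the forward step is a C-alkylation that must stop after one prenyl group. Reagent 8 comes from methyl diazoacetate 7 by electrophilic bromination at the diazo carbon.

## Alternatives that were turned down

Alternative 1: The quinone ring C is disconnected at C1'–C8a' and C4'–C4a', giving the 3-aryloxyfuran A2 and the aryne released by CsF from 2-(trimethylsilyl)phenyl triflate A3. The forward key step is a [4+2] cycloaddition to the oxa-bridged adduct A1 (racemic).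
- For: aryne–furan cycloadditions are among the most dependable ring-forming reactions, the aryne is symmetric so there is no regiochemical question, and the conditions are mild. On the reliability of the key step this alternative is stronger than the chosen route.
- Against: it builds the unsubstituted quinone half, which can simply be bought as 12, and leaves all of ring A to be made by other means. A2 needs a C–O coupling between a halofuran and a hindered ortho-substituted naphthol. A1 still needs bridge opening and an oxidation to reach the quinone, with oxidants that also threaten ring A and the prenyl group. An acid-labile MOM group must then be removed next to the prenyl group.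
- Comparison: the chosen strategy puts its one uncertain step into ring A, where the structural difficulty lies, and takes rings C and D from 12 in a single step.

Alternative 2: Ring A is disconnected at C2–C3, giving the ortho-alkynyl benzoylacetate A4. With Ph3PAuNTf2 the enol carbon attacks the distal alkyne carbon in a 6-endo-dig Conia-ene closure to the naphthol A5.
- For: the key step is a catalytic isomerisation with perfect atom economy, needs no diazo compound, and fixes the ester/prenyl relationship by connectivity. On safety and on freedom from carbenoid chemoselectivity it is stronger than the chosen route.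
- Against: A5 has hydrogen at C4. The C4 oxygen would have to be introduced late by para-oxidation to a quinone and reduction, in the presence of the prenyl group. That sequence ends at a hydroquinone whose two hydroxyls are undifferentiated and which would then face the oxidising bromoquinone. The skipped enyne of A4 is also prone to gold-mediated enyne cycloisomerisation and to isomerisation of its doubly activated CH2.
- Comparison: the chosen strategy carries both oxygens from the first step and differentiates them by origin, so no late oxidation is needed.

Alternative 3: Ring C is disconnected at C4'–C4a', giving the 4-hydroxy-4-phenylcyclobutenone A6. On heating in xylene it opens to a vinylketene that closes onto the phenyl ring (Moore rearrangement) to give the hydroquinone A7, one mild oxidation from the target.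
- For: the key step is thermal and reagent-free, the position of the aryloxy group on ring C is fixed by the cyclobutenone, and the ether bond would be formed with a non-oxidising squarate-type electrophile. On the ether-forming step this alternative is stronger, because it avoids the phenol-plus-quinone redox problem.
- Against: A6 requires an aryl-lithium or aryl-magnesium addition to a cyclobutenedione in the presence of the methyl ester of ring A. The thermolysis runs near 140 °C on a prenylated, electron-rich arene. Like alternative 1, it builds the trivial half and leaves ring A to be made separately with C4–OH selectively free.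
- Comparison: the chosen strategy answers the redox problem by keeping C1–O silylated through the coupling, and it builds the hard ring.

Key step: step 6

Remark: prenyl stands for 3-methylbut-2-en-1-yl. Compounds 5, 6 and 9 are racemic and drawn as one enantiomer; their stereocentres are erased in step 6.

Step 1
Reactants: 1 indane-1,3-dione; 2 prenyl bromide
Product: 3 2-prenylindane-1,3-dione
Conditions: 1 (2 equiv), K2CO3 (1 equiv), 2 (1 equiv, slow addition), MeCN, 0 °C to rt; base extraction, acidification
Reagents that add atoms: none
Why: SN2 C-alkylation of the stabilised 1,3-dione enolate with an allylic bromide; O-alkylation is disfavoured because it would create an indenone. The excess of the more acidic 1 keeps product 3 largely protonated, which should suppress a second prenylation, and 3 is separated from neutral by-products through its acidity.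

Step 2
Reactants: 3 2-prenylindane-1,3-dione
Product: 4 2-prenyl-3-(triisopropylsilyloxy)-1H-inden-1-one
Conditions: TIPSOTf, Et3N, CH2Cl2, 0 °C
Reagents that add atoms: triisopropylsilyl triflate, CC(C)[Si](OS(=O)(=O)C(F)(F)F)(C(C)C)C(C)C
Why: O-silylation of a vinylogous acid to the vinylogous silyl ester; the dione is symmetric, so only one product can form. The bulky triisopropylsilyl group should make the enol ether stable enough to handle and removes the acidic proton that would otherwise quench a hydride.

Step 3
Reactants: 4 2-prenyl-3-(triisopropylsilyloxy)-1H-inden-1-one
Product: 5 2-prenyl-3-(triisopropylsilyloxy)-1H-inden-1-ol (racemic)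
Conditions: iBu2AlH, toluene, −78 °C; aq. potassium sodium tartrate (KNaC4H4O6) work-up, no acid
Reagents that add atoms: none
Why: 1,2-reduction of a vinylogous ester carbonyl, as in the first half of a Stork–Danheiser sequence. The new carbinol centre forms as a racemate and needs no control because it is destroyed in step 6; the crude alcohol is carried on without exposure to acid.

Step 4
Reactants: 5 2-prenyl-3-(triisopropylsilyloxy)-1H-inden-1-ol
Product: 6 2-prenyl-1-(triethylsilyloxy)-3-(triisopropylsilyloxy)-1H-indene (racemic)
Conditions: TESCl, imidazole, DMAP (cat.), CH2Cl2, 0 °C to rt; Et3N-deactivated silica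
Reagents that add atoms: chlorotriethylsilane, CC[Si](Cl)(CC)CC
Why: Standard silylation of a secondary alcohol under basic conditions, which avoid ionisation of the allylic, benzylic C–O bond. The small triethylsilyl group marks the oxygen that will become C4–O.

Step 5
Reactants: 7 methyl diazoacetate
Product: 8 methyl bromodiazoacetate
Conditions: NBS, DBU, CH2Cl2, 0 °C, minutes; cold filtration through silica, used at once as a cold solution
Reagents that add atoms: N-bromosuccinimide, BrN1C(=O)CCC1=O
Why: Deprotonation at the diazo carbon and electrophilic bromination, the established preparation of halodiazoacetates. The reagent is thermally labile, so it is generated cold and used immediately.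

Step 6
Reactants: 6 2-prenyl-1-(triethylsilyloxy)-3-(triisopropylsilyloxy)-1H-indene; 8 methyl bromodiazoacetate
Product: 10 methyl 3-prenyl-4-(triethylsilyloxy)-1-(triisopropylsilyloxy)-2-naphthoate, via ring-fused bromocyclopropane 9 (not isolated)
Conditions: Rh2(esp)2 (1–2 mol %), Cs2CO3, CH2Cl2, 0 °C, slow addition of cold 8 (1.2 equiv), then rt
Reagents that add atoms: none
Why: Rh2(esp)2 decomposes 8 to an electrophilic bromo(methoxycarbonyl)carbenoid, which adds to the C2=C3 silyl enol ether of 6 in an asynchronous [2+1] cycloaddition (first bond to the nucleophilic C2, then closure on C3) from the face anti to the C1 triethylsilyloxy group, giving the cis-fused cyclopropane 9. In 9 the triisopropylsilyloxy oxygen pushes and bromide leaves, and a disrotatory 2π-electrocyclic cyclopropyl-to-allyl opening cleaves the former C2–C3 bond, so the carbene carbon comes to lie in a six-membered ring between the oxygen-bearing and the prenyl-bearing carbon. Loss of the proton on the triethylsilyloxy-bearing sp3 carbon to Cs2CO3 then aromatises ring A, which is therefore closed by one-carbon ring expansion of the five-membered ring and not by a cyclisation; both new skeletal bonds (C1–C2 and C2–C3 of the naphthalene) are made in the cyclopropanation. The closest known reaction type is the rhodium-catalysed halodiazoacetate cyclopropanation–ring expansion of indoles to quinoline-3-carboxylates and of indenes to naphthalenes, together with the halocarbene homologation of cyclic silyl enol ethers (Ciamician–Dennstedt type). No stereocentre remains, since the four of 9 are erased on aromatisation, and a bromide epimer that is not aligned for concerted opening can reach the same cation by reversible heterolysis of the donor–acceptor cyclopropane. Regiochemistry needs no control because 6 has a single enol C=C, so the ester must land between the triisopropylsilyloxy carbon and the prenyl carbon. The step needs chemoselectivity for the enol ether over the prenyl alkene: the enol ether is the stronger π-nucleophile (oxygen lone pair plus conjugation to the arene), and slow addition of a small excess of 8 keeps the carbenoid concentration low so that the side chains of 6 and 10 are left alone. The bulk of the triisopropylsilyl group should favour loss of the proton over loss of silicon from the intermediate cation.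

Step 7
Reactants: 10 methyl 3-prenyl-4-(triethylsilyloxy)-1-(triisopropylsilyloxy)-2-naphthoate
Product: 11 methyl 4-hydroxy-3-prenyl-1-(triisopropylsilyloxy)-2-naphthoate
Conditions: PPTS (cat.), MeOH/CH2Cl2, 0 °C to rt, argon
Reagents that add atoms: none
Why: Acid-catalysed methanolysis should remove triethylsilyl far faster than triisopropylsilyl on steric grounds. Electronics point the same way, since C4–O is the more basic oxygen while C1–O is conjugated with the ortho ester; the mild acid should leave the prenyl group untouched.

Step 8
Reactants: 11 methyl 4-hydroxy-3-prenyl-1-(triisopropylsilyloxy)-2-naphthoate; 12 2-bromo-1,4-naphthoquinone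
Product: 13 methyl 4-[(1,4-dioxo-1,4-dihydronaphthalen-2-yl)oxy]-3-prenyl-1-(triisopropylsilyloxy)-2-naphthoate
Conditions: Cs2CO3, MeCN (degassed), 0 °C to rt, argon
Reagents that add atoms: none
Why: Addition–elimination (vinylogous acyl substitution) of the phenoxide on the bromoquinone, the usual route to 2-aryloxy-1,4-naphthoquinones. C-attack is excluded because the ortho and para positions of the phenoxide are substituted, and with C1–O silylated no free hydroquinone is present to undergo redox exchange with 12.

Step 9
Reactants: 13 methyl 4-[(1,4-dioxo-1,4-dihydronaphthalen-2-yl)oxy]-3-prenyl-1-(triisopropylsilyloxy)-2-naphthoate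
Product: 14 rubioncolin C
Conditions: TBAF, AcOH, THF, 0 °C
Reagents that add atoms: none
Why: Fluoride cleavage of an aryl silyl ether whose phenoxide is a good leaving group (ortho ester). The acetic acid buffer should keep the medium from becoming basic enough to attack the aryloxyquinone or the methyl ester.

Compound list
1 | indane-1,3-dione | O=C1CC(=O)c2ccccc12 | starting material
2 | prenyl bromide (1-bromo-3-methylbut-2-ene) | CC(C)=CCBr | starting material
3 | 2-prenylindane-1,3-dione | CC(C)=CCC1C(=O)c2ccccc2C1=O | intermediate
4 | 2-prenyl-3-(triisopropylsilyloxy)-1H-inden-1-one | CC(C)=CCC1=C(O[Si](C(C)C)(C(C)C)C(C)C)c2ccccc2C1=O | intermediate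
5 | 2-prenyl-3-(triisopropylsilyloxy)-1H-inden-1-ol (racemic, one enantiomer drawn) | CC(C)=CCC1=C(O[Si](C(C)C)(C(C)C)C(C)C)c2ccccc2[C@H]1O | intermediate
6 | 2-prenyl-1-(triethylsilyloxy)-3-(triisopropylsilyloxy)-1H-indene (racemic, one enantiomer drawn) | CC(C)=CCC1=C(O[Si](C(C)C)(C(C)C)C(C)C)c2ccccc2[C@H]1O[Si](CC)(CC)CC | intermediate
7 | methyl diazoacetate | COC(=O)C=[N+]=[N-] | starting material
8 | methyl bromodiazoacetate | COC(=O)C(Br)=[N+]=[N-] | intermediate
9 | methyl 1-bromo-6a-prenyl-6-(triethylsilyloxy)-1a-(triisopropylsilyloxy)-1,1a,6,6a-tetrahydrocyclopropa[a]indene-1-carboxylate (racemic; expected isomer drawn: cis-fused, carbene carbon anti to the triethylsilyloxy group, bromide endo) | COC(=O)[C@]1(Br)[C@@]2(CC=C(C)C)[C@H](O[Si](CC)(CC)CC)c3ccccc3[C@@]12O[Si](C(C)C)(C(C)C)C(C)C | intermediate (not isolated)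
10 | methyl 3-prenyl-4-(triethylsilyloxy)-1-(triisopropylsilyloxy)-2-naphthoate | COC(=O)c1c(CC=C(C)C)c(O[Si](CC)(CC)CC)c2ccccc2c1O[Si](C(C)C)(C(C)C)C(C)C | intermediate
11 | methyl 4-hydroxy-3-prenyl-1-(triisopropylsilyloxy)-2-naphthoate | COC(=O)c1c(CC=C(C)C)c(O)c2ccccc2c1O[Si](C(C)C)(C(C)C)C(C)C | intermediate
12 | 2-bromo-1,4-naphthoquinone | O=C1C=C(Br)C(=O)c2ccccc12 | starting material
13 | methyl 4-[(1,4-dioxo-1,4-dihydronaphthalen-2-yl)oxy]-3-prenyl-1-(triisopropylsilyloxy)-2-naphthoate | COC(=O)c1c(CC=C(C)C)c(OC2=CC(=O)c3ccccc3C2=O)c2ccccc2c1O[Si](C(C)C)(C(C)C)C(C)C | intermediate
14 | rubioncolin C (methyl 4-[(1,4-dioxo-1,4-dihydronaphthalen-2-yl)oxy]-1-hydroxy-3-prenyl-2-naphthoate) | COC(=O)c1c(CC=C(C)C)c(OC2=CC(=O)c3ccccc3C2=O)c2ccccc2c1O | target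

Total step count: 9. Longest linear sequence: 8 steps (steps 1, 2, 3, 4, 6, 7, 8, 9 from indane-1,3-dione); step 5 is a one-step side branch.

Least certain steps

Step 6 (key step). Several things may go wrong:
- carbene transfer to the hindered, tetrasubstituted enol ether may be slow, so that carbene dimerisation or cyclopropanation of the prenyl alkene of 6 or 10 takes over;
- the zwitterion formed on first C–C bonding may collapse by silyl transfer to a simple C-alkylation product and not close to the cyclopropane;
- the cation formed on ring opening may lose the triisopropylsilyl group in place of the proton.

The last outcome is harmless, because it leads to the C1 naphthol that is compound F3 below, and re-silylation returns it to 10. Fallback for the other failure modes: give up the ring construction and take ring A from purchasable methyl 1,4-dihydroxy-2-naphthoate F1. Setting out from prenyl bromide 2, the monosodium phenoxide of F1 (NaH, toluene) is C-alkylated at C3, the only free position of ring A, by the phenoxide ortho-allylation used for naphthohydroquinone side chains in the vitamin K series. This should give methyl 1,4-dihydroxy-3-prenyl-2-naphthoate F2. TESCl and imidazole should silylate the non-chelated C4 hydroxyl to give methyl 1-hydroxy-3-prenyl-4-(triethylsilyloxy)-2-naphthoate F3. TIPSOTf and 2,6-lutidine then cap the chelated C1 hydroxyl, and the route is rejoined at 10.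

Step 1. The enolate of product 3 may be prenylated a second time, and some O-alkylation may occur. Fallback: form the C–C bond by condensation and conjugate reduction, which cannot over-alkylate. Setting out from 1, Knoevenagel condensation with 3-methylbut-2-enal F4 gives 2-(3-methylbut-2-en-1-ylidene)indane-1,3-dione F5. Hydride transfer from the Hantzsch ester to the carbon next to the ring (the remote terminus is blocked by its two methyl groups) should give 3, where the route is rejoined.

Step 3. The hydride reagent may attack silicon instead of the carbonyl, or the new hydroxyl may be eliminated on work-up to an indenone. Fallback: reverse the order of reduction and enol silylation. Setting out from 3, NaBH4 with a limited amount of hydride at low temperature in EtOH should give 3-hydroxy-2-prenylindan-1-one F6 as a mixture of diastereomers. TESCl and imidazole give 2-prenyl-3-(triethylsilyloxy)indan-1-one F7, and soft enolisation with TIPSOTf and Et3N converts both diastereomers into 6, where the route is rejoined. The known weakness of this sequence is that the acidic dione may be deprotonated by the borohydride and stall, which is why it is not the first choice.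

Step 8. Electron transfer from the electron-rich naphtholate to the bromoquinone may divert material into redox by-products, and carbonate may remove the triisopropylsilyl group before the coupling. Fallback: couple with a redox-inert partner and reveal the quinone afterwards. Setting out from 11, an Ullmann ether synthesis (CuI, N,N-dimethylglycine, Cs2CO3, dioxane, 90 °C) with 2-bromo-1,4-dimethoxynaphthalene F8 should give methyl 4-[(1,4-dimethoxynaphthalen-2-yl)oxy]-3-prenyl-1-(triisopropylsilyloxy)-2-naphthoate F9. Oxidative demethylation with (NH4)2Ce(NO3)6 in aqueous MeCN at 0 °C should act on the more electron-rich trioxygenated ring and give 13, where the route is rejoined.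

Further compounds
F1 | step 6 | methyl 1,4-dihydroxy-2-naphthoate | COC(=O)c1cc(O)c2ccccc2c1O
F2 | step 6 | methyl 1,4-dihydroxy-3-prenyl-2-naphthoate | COC(=O)c1c(CC=C(C)C)c(O)c2ccccc2c1O
F3 | step 6 | methyl 1-hydroxy-3-prenyl-4-(triethylsilyloxy)-2-naphthoate | COC(=O)c1c(CC=C(C)C)c(O[Si](CC)(CC)CC)c2ccccc2c1O
F4 | step 1 | 3-methylbut-2-enal | CC(C)=CC=O
F5 | step 1 | 2-(3-methylbut-2-en-1-ylidene)indane-1,3-dione | CC(C)=CC=C1C(=O)c2ccccc2C1=O
F6 | step 3 | 3-hydroxy-2-prenylindan-1-one (racemic, cis isomer drawn, mixture of diastereomers expected) | O=C1c2ccccc2[C@@H](O)[C@H]1CC=C(C)C
F7 | step 3 | 2-prenyl-3-(triethylsilyloxy)indan-1-one (racemic, cis isomer drawn, mixture of diastereomers expected) | O=C1c2ccccc2[C@@H](O[Si](CC)(CC)CC)[C@H]1CC=C(C)C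
F8 | step 8 | 2-bromo-1,4-dimethoxynaphthalene | COc1cc(Br)c(OC)c2ccccc12
F9 | step 8 | methyl 4-[(1,4-dimethoxynaphthalen-2-yl)oxy]-3-prenyl-1-(triisopropylsilyloxy)-2-naphthoate | COC(=O)c1c(CC=C(C)C)c(Oc2cc(OC)c3ccccc3c2OC)c2ccccc2c1O[Si](C(C)C)(C(C)C)C(C)C
A1 | alternative 1 | methyl 4-[(1,4-dihydro-1,4-epoxynaphthalen-2-yl)oxy]-1-(methoxymethoxy)-3-prenyl-2-naphthoate (racemic, one enantiomer drawn) | COCOc1c(C(=O)OC)c(CC=C(C)C)c(OC3=C[C@@H]4O[C@H]3c3ccccc34)c2ccccc12
A2 | alternative 1 | methyl 4-(furan-3-yloxy)-1-(methoxymethoxy)-3-prenyl-2-naphthoate | COCOc1c(C(=O)OC)c(CC=C(C)C)c(Oc3ccoc3)c2ccccc12
A3 | alternative 1 | 2-(trimethylsilyl)phenyl triflate | C[Si](C)(C)c1ccccc1OS(=O)(=O)C(F)(F)F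
A4 | alternative 2 | methyl 3-[2-(5-methylhex-4-en-1-yn-1-yl)phenyl]-3-oxopropanoate | COC(=O)CC(=O)c1ccccc1C#CCC=C(C)C
A5 | alternative 2 | methyl 1-hydroxy-3-prenyl-2-naphthoate | COC(=O)c1c(CC=C(C)C)cc2ccccc2c1O
A6 | alternative 3 | methyl 1-hydroxy-4-[(4-hydroxy-3-oxo-4-phenylcyclobut-1-en-1-yl)oxy]-3-prenyl-2-naphthoate (racemic, one enantiomer drawn) | COC(=O)c1c(CC=C(C)C)c(OC2=CC(=O)[C@@]2(O)c2ccccc2)c2ccccc2c1O
A7 | alternative 3 | methyl 4-[(1,4-dihydroxynaphthalen-2-yl)oxy]-1-hydroxy-3-prenyl-2-naphthoate | COC(=O)c1c(CC=C(C)C)c(Oc2cc(O)c3ccccc3c2O)c2ccccc2c1O
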